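0.909 is the number of this flask: substrate charge over reagent charge, which I call the spending ratio. Substrate, at 0.050 M, is charged in less than reagent, at 0.0550 M, so substrate is the limiting reagent.

the same everywhere: substrate 0.050 M; second catalyst 50 µM
- zeta: reagent 0.055 M; precatalyst 17 µM; run made earlier
- gamma: reagent 0.055 M; precatalyst 38 µM; run made earlier
- flask: reagent 0.0550 M; precatalyst 25 µM

| run | time / h | product / % |
|---|---|---|
| zeta | 3.00 | 7.3 |
| zeta | 6.00 | 22.1 |
| zeta | 10.0 | 39.8 |
| zeta | 15.0 | 58.4 |
| zeta | 20.0 | 70.8 |
| zeta | 25.0 | 80.3 |
| gamma | 2.00 | 7.1 |
| gamma | 3.00 | 13.3 |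
| gamma | 4.00 | 20.7 |
| gamma | 6.00 | 34.1 |
| gamma | 10.0 | 59.9 |
| gamma | 15.0 | 79.9 |
| gamma | 25.0 | 96.7 |

(standard deviation of a reading: 0.5 percentage points)

- "the catalyst" is free catalyst with its forms; second catalyst is a second catalyst
- what has left substrate counts as converted, also if it is not yet product
- no earlier run changes the charge of reagent; that part of a forecast is a guess

1. factor on the rate of making product when 30% of the substrate are converted if reagent is charged twice over
2. factor on the rate when 30% of the substrate are converted if precatalyst is charged at 250 µM instead

I keep the books on substrate. Each mole charged stands as substrate left, as converted but not yet product, or as product. I assume each mole of product takes one mole of reagent: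

c(reagent) = c(reagent, charged) − c(product)

Reagent left, as a share of its own charge = 1 − spending ratio × product share

The books close with 9.09% of the reagent over.

Reading product for conversion at 30%, doubling the reagent charge raises c(reagent) by 2.38. Gamma has the same substrate and reagent charges. Its mean rate from 4.00 h to 6.00 h is 1.04 times that from 6.00 h to 10.0 h. Over those stretches reagent left goes from 75.1% to 57.3%. Substrate falls too, so this is a rough reading:

reagent order = ln(1.04) / ln(75.1% / 57.3%) = 0.140

factor on the rate = 2.38 ^ 0.140 = 1.13

My books give no number for precatalyst.

The forecast gives 1.2 for reagent and 2.6 for precatalyst, and says “Reagent order is therefore low”. My 1.13 is lower than its 1.2.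

The flask gives 1.14 for reagent and 1.48 for precatalyst, so the forecast's precatalyst factor is 1.76 times the flask's.

    substrate + free catalyst → free catalyst + open intermediate (k = 4420 M⁻¹ h⁻¹)
    second catalyst + open intermediate ⇌ catalyst intermediate (K = 1400 M⁻¹, k = 14200 M⁻¹ h⁻¹)
    reagent + catalyst intermediate → second catalyst + product (k = 3580 M⁻¹ h⁻¹)
    precatalyst → free catalyst (k = 1.33 h⁻¹)

At 15.0 h the flask holds 70.1% product, so the spending ratio leaves 36.2% of the reagent, and the flask shows 36.2%. In gamma, 96.7% product at 25.0 h leaves 12.1%. The middle entry of the books is open intermediate: in the flask it is made at 0.961 of the rate it is used up at 6.68 h, and at 0.684 at 30.0 h. So in the flask it sinks from 9.11% at 15.0 h to 1.59% at 30.0 h, beside 94.4% product.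

The earlier runs and the new flask were computed for substances that don't exist; noise was put on by code.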